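A solid goes into a closed flask.

solid substrate 0.57 M; time 15 d

    starting material ⇌ target (K1 = 1.7, k1 = 0.0022 min⁻¹)
    starting material ⇌ isomer of the product A (K2 = 0.76, k2 = 4.2 × 10⁻⁴ min⁻¹)
    starting material ⇌ isomer of the product B (K3 = 0.51, k3 = 6.2 × 10⁻⁴ min⁻¹)
    solid substrate ⇌ starting material, rate k4*(cs4 - [starting material]) while solid is left; crystals form when [starting material] > cs4 (cs4 = 0.20 M, k4 = 0.0018 min⁻¹)
    target ⇌ isomer of the product C (K5 = 0.12, k5 = 5.8 × 10⁻⁵ min⁻¹)

* part of the solid substrate that has turned into other species by 15 d (what has only dissolved does not count)
* amount of target at 15 d, in percent of the solid substrate charged
* amount of starting material at 15 d, in percent of the solid substrate charged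
* amount of isomer of the product A at 15 d, in percent of the solid substrate charged

- as a solid, counted per litre of solution: solid substrate
- at the start none of the solid substrate is in solution
- what has only dissolved of solid substrate counts as not reacted
- starting material means what is dissolved; the solid is not counted in it
- run time (flask): 15 d

Two chemists disagree about this flask. The first argues from solubility: the charge of 0.57 M is more than the solubility of 0.20 M, so she expects solid to stay, with c(starting material) at its solubility, which is 35.1% of the charge. The second argues that whatever forms from starting material lowers c(starting material), so more solid can dissolve.

My own reckoning takes the second side and works with the fraction left. At equilibrium, each unit of c(starting material) carries 1.7 of target, 0.76 of isomer of the product A, 0.51 of isomer of the product B and 0.204 of isomer of the product C, so the dissolved forms add up to 4.17 units. Multiplied by the solubility, this gives the capacity of the solution, 0.835 M, the amount of solid substrate taken up at equilibrium with c(starting material) at its solubility. This flask's charge is below the capacity, so I expect no solid at the end, and the fraction left as starting material is the reciprocal of the sum, 24.0%, which means c(starting material) is 0.137 M.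

Two times allow for this. Dissolution slows as c(starting material) rises, so I take its rate with c(starting material) at the value just reckoned, which gives about 3.47 d for the whole charge, and the step from target to isomer of the product C, taken alone, relaxes with a half-life of 0.889 d. Both are shorter than the 15 d allowed.

The forecast takes the second side: conversion 76.04%, target 40.73%, starting material 23.96% and isomer of the product A 18.21%, on the ground that “the flask is essentially at equilibrium”.

The simulation gives 76.0%, 40.7%, 24.0% and 18.2%, with solid substrate at 0%. The second chemist is right for this flask.

In this flask at 15.0 d, the forward half-life of starting material towards target is 0.22 d, shorter than the 1.1 d towards isomer of the product A, and the forward rates stand at 5.2 to one. Yet the amounts stand at 2.24 to one, matching the ratio of equilibrium constants, 2.24: thermodynamic control.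

The neighbour flask with 1.4 M of solid substrate lies above the capacity, which is the first chemist's case: the capacity gives starting material 14.3%, solid 40.4% and conversion 45.4%. Computed, that flask shows 14.3%, 40.5% and 45.2%.

The constants come from no measurement; the run is a simulation.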